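A direct plan would condense 2,5-dibromobenzaldehyde A1 with ethyl azidoacetate A2 to the azidocinnamate A3, would close the pyrrole ring by thermal nitrene C–H insertion to indole ester A4, would saponify to acid A5 and decarboxylate over copper powder to 4,7-dibromoindole A6, and would end with C3 chlorination to 3-chloroindole A7 and C2 bromination. Its weakest steps would be: (a) the saponification and decarboxylation, two steps that would only erase a handle the ring closure required, the second near 210 °C where C–Br reduction threatens; (b) the final C2 bromination of the labile 3-chloroindole, where ipso attack at C3 and halogen migration or exchange could scramble the pattern on the most precious material; (c) the azide condensation and thermolysis, which would need a large excess of a hazardous azide and high dilution.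

New plan: the retrosynthesis cuts C3a–C4 and C7–C7a. The enabling feature is the benzo ring itself: Br on C4 and C7 and H on C5 and C6 make a symmetric BrC=CH–CH=CBr unit, which is the diene of 2,5-dibromothiophene 1,1-dioxide, and C3a–C7a is a pyrrole C=C bond. The pyrrole ring comes first and receives Cl (β, by Br/Li exchange) and Br (both α-sites) before any fusion. The benzene ring arises last by [4+2] cycloaddition, loss of SO2 and loss of HBr, the spare α-bromine being the traceless leaving group. Hence there is no carboxyl handle, no azide and no halogenation of an indole.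

Key step: step 4

Remark: the target is achiral; the sp3 centres of the two not-isolated intermediates of the key step are racemic and are erased on aromatisation. The silylated bromopyrrole and the dibromothiophene that open the two branches are taken as purchased.

Step 1
Reactants: 1 3-bromo-1-(triisopropylsilyl)-1H-pyrrole
Product: 3 3-chloro-1-(triisopropylsilyl)-1H-pyrrole, via 3-lithio-1-(triisopropylsilyl)-1H-pyrrole 2 (not isolated)
Conditions: n-BuLi (1.05 equiv), THF, −78 °C, 20 min; C2Cl6 (1.2 equiv), −78 °C → rt
Reagents that add atoms: hexachloroethane, ClC(Cl)(Cl)C(Cl)(Cl)Cl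
Why: Bromine–lithium exchange at the β-position (the bulky N-silyl group shields both α-positions from metalation) followed by electrophilic chlorination of the aryllithium should place the chlorine exactly where the bromine stood.

Step 2
Reactants: 3 3-chloro-1-(triisopropylsilyl)-1H-pyrrole
Product: 6 tert-butyl 2,5-dibromo-3-chloro-1H-pyrrole-1-carboxylate, via 3-chloro-1H-pyrrole 4 (not isolated), via 2,5-dibromo-3-chloro-1H-pyrrole 5 (not isolated)
Conditions: Bu4NF (1.05 equiv), THF, 0 °C, 20 min; NBS (2.05 equiv), −78 °C, 2 h, dark; then Boc2O (1.5 equiv), Et3N (1.5 equiv), DMAP (0.1 equiv), −78 °C → rt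
Reagents that add atoms: N-bromosuccinimide, O=C1CCC(=O)N1Br; di-tert-butyl dicarbonate, CC(C)(C)OC(=O)OC(=O)OC(C)(C)C
Why: Fluoride N-desilylation frees the NH-pyrrole, electrophilic aromatic substitution should then take both α-positions (C2 and C5, the most nucleophilic sites), and immediate DMAP-catalysed N-acylation should trap the labile α,α'-dibromopyrrole as a stable carbamate.

Step 3
Reactants: 7 2,5-dibromothiophene
Product: 9 2,5-dibromothiophene 1,1-dioxide, via 2,5-dibromothiophene 1-oxide 8 (not isolated)
Conditions: H2O2 (as its urea adduct, 4 equiv), (CF3CO)2O (6 equiv), MeCN, 0 °C → rt; aq. NaHCO3 wash, crystallise, store cold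
Reagents that add atoms: hydrogen peroxide, OO
Why: Peracid S-oxidation with peroxytrifluoroacetic acid, formed in the flask from the anhydride and hydrogen peroxide, should oxidise even the electron-poor sulfur of a dihalothiophene twice (S-oxide, then S,S-dioxide), and the two α-bromines should shield the resulting non-aromatic diene from self-dimerisation so that it can be isolated.

Step 4
Reactants: 6 tert-butyl 2,5-dibromo-3-chloro-1H-pyrrole-1-carboxylate; 9 2,5-dibromothiophene 1,1-dioxide
Product: 12 tert-butyl 2,4,7-tribromo-3-chloro-1H-indole-1-carboxylate, via bridged sulfone cycloadduct 10 (not isolated), via 7a-bromo-3a,7a-dihydroindole 11 (not isolated)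
Conditions: 6 (1.0 equiv, 0.5 M), CaCO3 (2 equiv), PhCl, 120 °C; 9 (2.0 equiv) in PhCl added over 6 h; N2 sweep, dark
Reagents that add atoms: none
Why: Proposed new method: the electron-poor, non-aromatic diene of 9 should add across the C4=C5 bond of 6 in an inverse-demand [4+2] cycloaddition, the 7-thiabicyclo[2.2.1]heptene sulfone 10 should extrude SO2 cheletropically, and the C7a–Br bond of 11 (α to the carbamate nitrogen and allylic) should ionise so that loss of H3a aromatises the new ring, CaCO3 taking up the HBr so that the Boc group survives. The closest known reaction type is the benzannulation of alkenes, enamines and enol ethers by thiophene 1,1-dioxides (cycloaddition, SO2 loss, then loss of amine, alcohol or HX), including the dimerisation of thiophene dioxides themselves; new is a pyrrole C=C bond as the 2π partner with its α-bromine as leaving group, which makes 6 a 2,3-pyrrolyne equivalent. The benzene ring is closed by an intermolecular, suprafacial [4+2] closure that forms C3a–C4 and C7–C7a at once. The two sp3 centres created at C3a and C7a (cis, racemic) are erased on aromatisation, so no stereocontrol is needed. The step needs site selectivity for C4=C5 over C2=C3, secured because C2=C3 is fully substituted (Br, Cl) while C4 carries H, and it has no regiochemical question because diene 9 has a twofold axis through sulfur that makes its two termini equivalent; it also needs the cross-reaction to beat self-dimerisation of 9, which the flanking bromines of 9 should retard and slow addition of 9 to concentrated 6 should suppress further. N-Acylation should lower the aromatic stabilisation of the pyrrole and keep the α-bromopyrrole intact at 120 °C.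

Step 5
Reactants: 12 tert-butyl 2,4,7-tribromo-3-chloro-1H-indole-1-carboxylate
Product: 13 2,4,7-tribromo-3-chloro-1H-indole
Conditions: K2CO3 (0.5 equiv), MeOH/THF 1:1, 0 °C → rt; aq. NH4Cl; dark
Reagents that add atoms: none
Why: Methanolysis of an N-acylindole (acyl transfer to methoxide) should be easy because the carbamate is twisted between the C2 and C7 bromines and the tetrahalogenated indolide is a good leaving group, and neither acid nor heat touches the 2-bromo-3-chloroindole.

Compound list
1 | 3-bromo-1-(triisopropylsilyl)-1H-pyrrole | CC(C)[Si](C(C)C)(C(C)C)n1ccc(Br)c1 | starting material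
2 | 3-lithio-1-(triisopropylsilyl)-1H-pyrrole | [Li]c1ccn([Si](C(C)C)(C(C)C)C(C)C)c1 | intermediate (not isolated)
3 | 3-chloro-1-(triisopropylsilyl)-1H-pyrrole | CC(C)[Si](C(C)C)(C(C)C)n1ccc(Cl)c1 | intermediate
4 | 3-chloro-1H-pyrrole | Clc1cc[nH]c1 | intermediate (not isolated)
5 | 2,5-dibromo-3-chloro-1H-pyrrole | Clc1cc(Br)[nH]c1Br | intermediate (not isolated)
6 | tert-butyl 2,5-dibromo-3-chloro-1H-pyrrole-1-carboxylate | CC(C)(C)OC(=O)n1c(Br)cc(Cl)c1Br | intermediate
7 | 2,5-dibromothiophene | Brc1ccc(Br)s1 | starting material
8 | 2,5-dibromothiophene 1-oxide | O=S1C(Br)=CC=C1Br | intermediate (not isolated)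
9 | 2,5-dibromothiophene 1,1-dioxide | O=S1(=O)C(Br)=CC=C1Br | intermediate
10 | tert-butyl 2,4,7,7a-tetrabromo-3-chloro-3a,4,7,7a-tetrahydro-4,7-episulfano-1H-indole-1-carboxylate S,S-dioxide (bridged sulfone cycloadduct; racemic, endo/exo not defined, drawn without configuration) | CC(C)(C)OC(=O)N1C(Br)=C(Cl)C2C1(Br)C1(Br)C=CC2(Br)S1(=O)=O | intermediate (not isolated)
11 | tert-butyl 2,4,7,7a-tetrabromo-3-chloro-3a,7a-dihydro-1H-indole-1-carboxylate (cis-fused, racemic, relative configuration drawn) | CC(C)(C)OC(=O)N1C(Br)=C(Cl)[C@@H]2C(Br)=CC=C(Br)[C@]12Br | intermediate (not isolated)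
12 | tert-butyl 2,4,7-tribromo-3-chloro-1H-indole-1-carboxylate | CC(C)(C)OC(=O)n1c(Br)c(Cl)c2c(Br)ccc(Br)c12 | intermediate
13 | 2,4,7-tribromo-3-chloro-1H-indole | Clc1c(Br)[nH]c2c(Br)ccc(Br)c12 | target

Total step count: 5. Longest linear sequence: 4 (steps 1, 2, 4, 5); step 3 is a one-step side branch.

Steps most likely to fail

Step 4 (Proposed new method). The cycloaddition may stall because the 2π partner is an aromatic, hindered bromo-enecarbamate; self-dimerisation of the diene, reaction of the pyrrole as the 4π partner, or acid-induced loss of the Boc group may then take over. The fallback uses known reaction types only and sets out from 9. The dioxide would be heated (PhMe, 100 °C) with commercial tert-butyl 2,3-dihydro-1H-pyrrole-1-carboxylate, an electron-rich cyclic enecarbamate of the class (enamines, enol ethers) that thiophene dioxides are known to annulate. This would give the bridged sulfone cycloadduct F1, which would lose SO2 to cis-fused tert-butyl 4,7-dibromo-2,3,3a,7a-tetrahydro-1H-indole-1-carboxylate F2. DDQ would aromatise the carbocycle at rt to tert-butyl 4,7-dibromoindoline-1-carboxylate F3 and then, in refluxing 1,4-dioxane, dehydrogenate the five-membered ring to tert-butyl 4,7-dibromo-1H-indole-1-carboxylate F4. NCS in DMF would chlorinate C3 of the N-acylindole to tert-butyl 4,7-dibromo-3-chloro-1H-indole-1-carboxylate F5. Lithium diisopropylamide (LDA; THF, −78 °C) would metalate C2 to tert-butyl 4,7-dibromo-3-chloro-2-lithio-1H-indole-1-carboxylate F6, and quenching with BrCCl2CCl2Br would come back to the route at 12. Both halogens of the five-membered ring would then be set by position-specific steps on a carbamate-stabilised indole.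

Step 2. Over-bromination at C4 and oxidative oligomerisation of the unprotected halopyrroles may occur before the acylation takes hold. The fallback sets out from 3 and installs the bromines by directed metalation on the acylated pyrrole instead of by electrophilic substitution on the free one. Bu4NF and then Boc2O/DMAP would give, through 4, tert-butyl 3-chloro-1H-pyrrole-1-carboxylate F7. Lithium 2,2,6,6-tetramethylpiperidide (LiTMP, 2.5 equiv; THF, −78 °C) would deprotonate both α-positions to tert-butyl 3-chloro-2,5-dilithio-1H-pyrrole-1-carboxylate F8, and BrCCl2CCl2Br would come back to the route at 6.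

Step 3. S-Oxidation of the electron-poor thiophene may stop short, and the intermediate S-oxide may be lost to [4+2] self-condensation. The fallback sets out from 7 and makes the sulfur electron-rich before oxidation. Double bromine–lithium exchange (n-BuLi, 2.2 equiv, THF, −78 → −20 °C) would give 2,5-dilithiothiophene F9, and Me3SiCl would give 2,5-bis(trimethylsilyl)thiophene F10. mCPBA (CH2Cl2, rt) would oxidise this to 2,5-bis(trimethylsilyl)thiophene 1,1-dioxide F11, and ipso-bromodesilylation with Br2/AgBF4 (CH2Cl2, 0 °C) would come back to the route at 9.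

Further compounds
F1 | step 4 | tert-butyl 4,7-dibromo-2,3,3a,4,7,7a-hexahydro-4,7-episulfano-1H-indole-1-carboxylate S,S-dioxide (bridged sulfone cycloadduct, racemic) | CC(C)(C)OC(=O)N1CCC2C1C1(Br)C=CC2(Br)S1(=O)=O
F2 | step 4 | tert-butyl 4,7-dibromo-2,3,3a,7a-tetrahydro-1H-indole-1-carboxylate (cis-fused, racemic) | CC(C)(C)OC(=O)N1CC[C@@H]2C(Br)=CC=C(Br)[C@H]12
F3 | step 4 | tert-butyl 4,7-dibromoindoline-1-carboxylate | CC(C)(C)OC(=O)N1CCc2c(Br)ccc(Br)c12
F4 | step 4 | tert-butyl 4,7-dibromo-1H-indole-1-carboxylate | CC(C)(C)OC(=O)n1ccc2c(Br)ccc(Br)c12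
F5 | step 4 | tert-butyl 4,7-dibromo-3-chloro-1H-indole-1-carboxylate | CC(C)(C)OC(=O)n1cc(Cl)c2c(Br)ccc(Br)c12
F6 | step 4 | tert-butyl 4,7-dibromo-3-chloro-2-lithio-1H-indole-1-carboxylate | CC(C)(C)OC(=O)n1c([Li])c(Cl)c2c(Br)ccc(Br)c12
F7 | step 2 | tert-butyl 3-chloro-1H-pyrrole-1-carboxylate | CC(C)(C)OC(=O)n1ccc(Cl)c1
F8 | step 2 | tert-butyl 3-chloro-2,5-dilithio-1H-pyrrole-1-carboxylate | CC(C)(C)OC(=O)n1c([Li])cc(Cl)c1[Li]
F9 | step 3 | 2,5-dilithiothiophene | [Li]c1ccc([Li])s1
F10 | step 3 | 2,5-bis(trimethylsilyl)thiophene | C[Si](C)(C)c1ccc([Si](C)(C)C)s1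
F11 | step 3 | 2,5-bis(trimethylsilyl)thiophene 1,1-dioxide | C[Si](C)(C)C1=CC=C([Si](C)(C)C)S1(=O)=O
A1 | direct plan | 2,5-dibromobenzaldehyde | O=Cc1cc(Br)ccc1Br
A2 | direct plan | ethyl azidoacetate | CCOC(=O)CN=[N+]=[N-]
A3 | direct plan | ethyl (Z)-2-azido-3-(2,5-dibromophenyl)prop-2-enoate | CCOC(=O)/C(N=[N+]=[N-])=C/c1cc(Br)ccc1Br
A4 | direct plan | ethyl 4,7-dibromo-1H-indole-2-carboxylate | CCOC(=O)c1cc2c(Br)ccc(Br)c2[nH]1
A5 | direct plan | 4,7-dibromo-1H-indole-2-carboxylic acid | OC(=O)c1cc2c(Br)ccc(Br)c2[nH]1
A6 | direct plan | 4,7-dibromo-1H-indole | Brc1ccc(Br)c2[nH]ccc12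
A7 | direct plan | 4,7-dibromo-3-chloro-1H-indole | Clc1c[nH]c2c(Br)ccc(Br)c12
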